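**Plan**

1. Cuts: O1–C2 of the dihydrobenzofuran; the two lactone C–CH2Ar bonds (C3 side to ring C, C4 side to ring B); C7–C8 of each 1,2-diaryl-1,3-diol unit; aryl–CH2CO back to a Claisen-installed allyl group.
2. Enabling feature: C2 is a benzylic ether carbon para to the ring-D hydroxyl (quinone-methide-capable), and C2 and the CH2OH carbon both sit on C3. O–C2–C3–CH2 can therefore be stored as an oxetane, with the ring-C phenol oxygen (O1) five atoms from C2.
3. Forward: methyl vanillate gives one arylacetic acid (7), activated once as its acid chloride (8), which gives two near-mirror-image anti-aldol diols. One is locked as a silylene with ring A O-benzylated (stays open); the other is spring-loaded as a trans-oxetane with ring D O-silylated.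
4. Ring order: the lactone forms first (succinate alkylation with the ring-B bromide, reduction–lactonisation), then alkylation with the ring-C bromide joins the halves. Fluoride then frees the phenols, and oxetane → quinone methide → dihydrobenzofuran closes the last ring; silylene and benzyl come off at the end.
5. Stereochemistry: C7/C8 of both units from (S)- and (R)-4-benzyloxazolidinone in the magnesium-catalysed anti-aldol; lactone C4 from the (R)-oxazolidinone succinate alkylation; lactone C3 trans by substrate control; dihydrobenzofuran C2 set trans by C3 in the reversible quinone methide closure.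

Key step: step 24

Remarks:
- Locants: in each three-carbon unit C7 is the O-bearing benzylic carbon, C8 the carbon on ring B or ring C, C9 the CH2O carbon. Ring A is the outer ring of the open unit, ring B its inner ring, ring C the benzo ring of the dihydrobenzofuran, ring D the aryl group at C2.
- Shorthand: "Ar" = 3-methoxy-5-(methoxycarbonyl)-2-(triisopropylsilyloxy)phenyl. "Benzyl group B" = 3-[(4S,5S)-4-(4-benzyloxy-3-methoxyphenyl)-2,2-di-tert-butyl-1,3,2-dioxasilinan-5-yl]-5-methoxy-4-(triisopropylsilyloxy)benzyl. "Benzyl group C" = 3-methoxy-5-{(2R,3R)-2-[3-methoxy-4-(triisopropylsilyloxy)phenyl]oxetan-3-yl}-4-(triisopropylsilyloxy)benzyl.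
- Assumption: the magnesium-catalysed anti-aldol of the N-arylacetyl imides follows the chelated-enolate model known for N-propionyl imides (aldehyde anti to the 4-benzyl group), so the (S)-auxiliary gives the (7S,8S)-diol and the (R)-auxiliary the (7R,8R)-diol.

**Route**

Step 1
Reactants: 1 methyl vanillate (methyl 4-hydroxy-3-methoxybenzoate); 2 allyl bromide
Product: 3 methyl 4-(allyloxy)-3-methoxybenzoate
Conditions: K2CO3, DMF, 60 °C
Reagents that add atoms: none
Why: Williamson etherification of the phenoxide with the allylic bromide (SN2); no stereocentre is formed.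

Step 2
Reactants: 3 methyl 4-(allyloxy)-3-methoxybenzoate
Product: 4 methyl 3-allyl-4-hydroxy-5-methoxybenzoate
Conditions: N,N-diethylaniline, 200 °C
Reagents that add atoms: none
Why: Aromatic Claisen rearrangement ([3,3]-sigmatropic shift, then tautomerisation) should deliver the allyl group to the only free ortho position, which places the future CH2CO arm next to the oxygen that later closes the ring.

Step 3
Reactants: 4 methyl 3-allyl-4-hydroxy-5-methoxybenzoate
Product: 5 methyl 3-allyl-5-methoxy-4-(triisopropylsilyloxy)benzoate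
Conditions: iPr3SiOTf, 2,6-lutidine, CH2Cl2, 0 °C to rt
Reagents that add atoms: triisopropylsilyl triflate CC(C)[Si](OS(=O)(=O)C(F)(F)F)(C(C)C)C(C)C
Why: Silylation of the hindered phenol with the silyl triflate gives an aryl silyl ether that should withstand oxidants, hydrides and amide bases and leave only with fluoride.

Step 4
Reactants: 5 methyl 3-allyl-5-methoxy-4-(triisopropylsilyloxy)benzoate
Product: 7 [3-methoxy-5-(methoxycarbonyl)-2-(triisopropylsilyloxy)phenyl]acetic acid, via arylacetaldehyde 6 (not isolated)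
Conditions: OsO4 (cat.), NaIO4, 2,6-lutidine, dioxane/H2O, rt; then NaClO2, NaH2PO4, 2-methyl-2-butene, tBuOH/H2O, 0 °C
Reagents that add atoms: sodium periodate [Na+].[O-]I(=O)(=O)=O (oxygen passed on through OsO4); sodium chlorite [Na+].[O-]Cl=O
Why: Lemieux–Johnson cleavage of the terminal alkene followed by Pinnick oxidation of the crude aldehyde converts the allyl group into the acetic acid arm without touching silyl ether or ester.

Step 5
Reactants: 7 [3-methoxy-5-(methoxycarbonyl)-2-(triisopropylsilyloxy)phenyl]acetic acid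
Product: 8 [3-methoxy-5-(methoxycarbonyl)-2-(triisopropylsilyloxy)phenyl]acetyl chloride
Conditions: (COCl)2, DMF (cat.), CH2Cl2, 0 °C to rt; volatiles removed, used at once
Reagents that add atoms: oxalyl chloride ClC(=O)C(Cl)=O
Why: Chlorination of the carboxylic acid through the catalytic chloroiminium species gives the acyl chloride with only gaseous by-products, so one batch can be divided between the two enantiomeric auxiliaries (steps 6 and 13) while the hindered aryl silyl ether and the methyl ester should stay intact.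

Step 6
Reactants: 8 [3-methoxy-5-(methoxycarbonyl)-2-(triisopropylsilyloxy)phenyl]acetyl chloride; 9 (S)-4-benzyloxazolidin-2-one
Product: 10 (S)-4-benzyl-3-(Ar-acetyl)oxazolidin-2-one
Conditions: Et3N, DMAP (cat.), CH2Cl2, 0 °C
Reagents that add atoms: none
Why: DMAP-catalysed N-acylation of the oxazolidinone by the acid chloride attaches the auxiliary, with acyl transfer at 0 °C expected to outpace ketene formation; no stereocentre is formed.

Step 7
Reactants: 10 (S)-4-benzyl-3-(Ar-acetyl)oxazolidin-2-one; 11 4-(benzyloxy)-3-methoxybenzaldehyde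
Product: 13 (S)-4-benzyl-3-{(2R,3S)-3-[4-(benzyloxy)-3-methoxyphenyl]-3-hydroxy-2-Ar-propanoyl}oxazolidin-2-one, via trimethylsilyl ether 12 (not isolated)
Conditions: MgCl2 (20 mol %), Et3N, Me3SiCl, EtOAc, rt; then CF3CO2H (cat.), MeOH, 0 °C
Reagents that add atoms: none
Why: Magnesium halide-catalysed direct anti-aldol addition of an N-acyloxazolidinone (soft enolisation, silyl trapping of the aldolate): the chelated Z-enolate should be attacked on the face away from the 4-benzyl group through an open boat-like transition state, which sets C8 and C7 (7S,8S after auxiliary removal) in one step.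

Step 8
Reactants: 13 anti-aldol adduct of the (S)-series
Product: 14 methyl 3-{(1S,2S)-1-[4-(benzyloxy)-3-methoxyphenyl]-1,3-dihydroxypropan-2-yl}-5-methoxy-4-(triisopropylsilyloxy)benzoate
Conditions: NaBH4, THF/H2O, 0 °C to rt
Reagents that add atoms: none
Why: Reductive cleavage of the imide by borohydride (hydride at the exocyclic carbonyl, then reduction of the released aldehyde) should leave the aryl methyl ester and both new stereocentres untouched.

Step 9
Reactants: 14 (7S,8S)-diol
Product: 15 methyl 3-{(4S,5S)-4-[4-(benzyloxy)-3-methoxyphenyl]-2,2-di-tert-butyl-1,3,2-dioxasilinan-5-yl}-5-methoxy-4-(triisopropylsilyloxy)benzoate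
Conditions: tBu2Si(OTf)2, 2,6-lutidine, CH2Cl2, 0 °C
Reagents that add atoms: di-tert-butylsilyl bis(triflate) CC(C)(C)[Si](OS(=O)(=O)C(F)(F)F)(OS(=O)(=O)C(F)(F)F)C(C)(C)C
Why: Cyclic silylene formation across the 1,3-diol gives an unstrained six-membered ring that should keep the open unit inert to base, hydride and weak acid until step 25.

Step 10
Reactants: 15 silylene ester
Product: 16 benzyl group B attached to OH (the benzylic alcohol from 15)
Conditions: iBu2AlH, CH2Cl2, −78 °C
Reagents that add atoms: none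
Why: Hydride reduction of the aryl methyl ester to the benzylic alcohol; silyl groups and benzyl ether are inert at this temperature.

Step 11
Reactants: 16 benzylic alcohol of the ring-B series
Product: 17 benzyl group B attached to Br (ring-B bromide)
Conditions: CBr4, PPh3, CH2Cl2, 0 °C
Reagents that add atoms: carbon tetrabromide BrC(Br)(Br)Br
Why: Appel bromination of the primary benzylic alcohol under near-neutral conditions gives the electrophile for the first enolate alkylation.

Step 12
Reactants: 18 vanillin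
Product: 19 3-methoxy-4-(triisopropylsilyloxy)benzaldehyde
Conditions: iPr3SiCl, imidazole, DMF, rt
Reagents that add atoms: chlorotriisopropylsilane CC(C)[Si](Cl)(C(C)C)C(C)C
Why: Silylation of the phenol, so that ring D can be unmasked by fluoride together with the ring-C phenol in step 24.

Step 13
Reactants: 8 [3-methoxy-5-(methoxycarbonyl)-2-(triisopropylsilyloxy)phenyl]acetyl chloride; 20 (R)-4-benzyloxazolidin-2-one
Product: 21 (R)-4-benzyl-3-(Ar-acetyl)oxazolidin-2-one
Conditions: Et3N, DMAP (cat.), CH2Cl2, 0 °C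
Reagents that add atoms: none
Why: The same DMAP-catalysed N-acylation as step 6, with a second portion of acid chloride 8 and the enantiomeric auxiliary.

Step 14
Reactants: 21 (R)-4-benzyl-3-(Ar-acetyl)oxazolidin-2-one; 19 3-methoxy-4-(triisopropylsilyloxy)benzaldehyde
Product: 23 (R)-4-benzyl-3-{(2S,3R)-3-hydroxy-3-[3-methoxy-4-(triisopropylsilyloxy)phenyl]-2-Ar-propanoyl}oxazolidin-2-one, via trimethylsilyl ether 22 (not isolated)
Conditions: MgCl2 (20 mol %), Et3N, Me3SiCl, EtOAc, rt; then CF3CO2H (cat.), MeOH, 0 °C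
Reagents that add atoms: none
Why: The mirror-image magnesium-catalysed anti-aldol of step 7, in which the (R)-auxiliary should set C8 as S (the future C3 of the dihydrobenzofuran) and C7 as R.

Step 15
Reactants: 23 anti-aldol adduct of the (R)-series
Product: 24 methyl 3-{(1R,2R)-1,3-dihydroxy-1-[3-methoxy-4-(triisopropylsilyloxy)phenyl]propan-2-yl}-5-methoxy-4-(triisopropylsilyloxy)benzoate
Conditions: NaBH4, THF/H2O, 0 °C to rt
Reagents that add atoms: none
Why: Borohydride cleavage of the imide as in step 8, chemoselective over the aryl ester.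

Step 16
Reactants: 24 (7R,8R)-diol
Product: 25 (2R,3R)-3-hydroxy-3-[3-methoxy-4-(triisopropylsilyloxy)phenyl]-2-Ar-propyl 4-methylbenzenesulfonate
Conditions: TsCl, Et3N, DMAP (cat.), CH2Cl2, 0 °C
Reagents that add atoms: tosyl chloride Cc1ccc(cc1)S(Cl)(=O)=O
Why: Sulfonylation should select the primary hydroxyl over the hindered secondary benzylic one.

Step 17
Reactants: 25 primary tosylate
Product: 26 methyl 3-methoxy-5-{(2R,3R)-2-[3-methoxy-4-(triisopropylsilyloxy)phenyl]oxetan-3-yl}-4-(triisopropylsilyloxy)benzoate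
Conditions: NaH, THF, 0 °C to rt
Reagents that add atoms: none
Why: Intramolecular Williamson etherification (4-exo-tet) of the alkoxide onto the primary tosylate leaves C7 and C8 untouched, so the anti-diol should give the trans-2,3-diaryloxetane, the less strained diastereomer.

Step 18
Reactants: 26 trans-oxetane ester
Product: 27 benzyl group C attached to OH (the benzylic alcohol from 26)
Conditions: iBu2AlH, THF, −78 °C
Reagents that add atoms: none
Why: Ester reduction at low temperature in a coordinating solvent, where the hydride should not open the oxetane.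

Step 19
Reactants: 27 oxetane benzylic alcohol
Product: 28 benzyl group C attached to Br (ring-C bromide)
Conditions: CBr4, PPh3, 2,6-lutidine, CH2Cl2, −20 °C
Reagents that add atoms: carbon tetrabromide BrC(Br)(Br)Br
Why: Appel bromination buffered with lutidine, so that no acid reaches the oxetane; the bromide is used at once.

Step 20
Reactants: 20 (R)-4-benzyloxazolidin-2-one; 29 methyl 4-chloro-4-oxobutanoate
Product: 30 (R)-4-benzyl-3-(4-methoxy-4-oxobutanoyl)oxazolidin-2-one
Conditions: Et3N, DMAP (cat.), CH2Cl2, 0 °C to rt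
Reagents that add atoms: none
Why: N-acylation of the oxazolidinone with the acid chloride gives the chiral succinate that supplies all four lactone carbons.

Step 21
Reactants: 30 (R)-4-benzyl-3-(4-methoxy-4-oxobutanoyl)oxazolidin-2-one; 17 ring-B bromide
Product: 32 (R)-4-benzyl-3-[(2R)-2-(benzyl group B)-4-methoxy-4-oxobutanoyl]oxazolidin-2-one, via sodium enolate 31 (not isolated)
Conditions: NaN(SiMe3)2, THF, −78 °C; then 17, −78 to −40 °C
Reagents that add atoms: none
Why: Auxiliary-controlled alkylation of the chelated sodium Z-enolate of the imide (more acidic than the ester end) from the face opposite the 4-benzyl group should set the future lactone C4 as R.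

Step 22
Reactants: 32 alkylated succinate imide
Product: 34 (4R)-4-(benzyl group B)dihydrofuran-2(3H)-one, via hydroxy ester 33 (not isolated)
Conditions: NaBH4, THF/H2O, 0 °C to rt; then aq. citric acid, rt
Reagents that add atoms: none
Why: Borohydride cleaves the imide to the primary alcohol, which lactonises onto the methyl ester (5-exo-trig acyl substitution) to close the butyrolactone without touching C4.

Step 23
Reactants: 34 (4R)-lactone; 28 ring-C bromide
Product: 36 (3R,4R)-3-(benzyl group C)-4-(benzyl group B)dihydrofuran-2(3H)-one, via lithium enolate 35 (not isolated)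
Conditions: LiN(SiMe3)2, THF, −78 °C; then 28, DMPU, −78 to −30 °C
Reagents that add atoms: none
Why: Alkylation of the lactone lithium enolate anti to the C4 substituent (1,2-induction in the five-membered enolate, the standard entry to trans-dibenzylbutyrolactones) should set C3 as R.

Step 24
Reactants: 36 (3R,4R)-lactone carrying the silylene-locked open unit and the trans-oxetane
Product: 39 (3R,4R)-lactone whose C3 benzyl group is the (2S,3R)-2-(4-hydroxy-3-methoxyphenyl)-3-(hydroxymethyl)-7-methoxy-2,3-dihydrobenzofuran-5-ylmethyl group and whose C4 benzyl group is the free ring-B phenol with the silylene intact, via tris-phenol oxetane 37 (not isolated), via quinone methide 38 (not isolated)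
Conditions: Bu4NF, AcOH (1:1), THF, 0 °C to rt
Reagents that add atoms: none
Why: Proposed new method: Fluoride removes the three aryl silyl groups; the freed 4-hydroxy-3-methoxyphenyl group on oxetane C2 then pushes electrons through ring D while acetic acid hydrogen-bonds to the oxetane oxygen, so the strained benzylic C2–O bond should break in a 1,6-elimination that gives the para-quinone methide 38 and uncovers the hydroxymethyl group, after which the ring-C phenol adds to the methide carbon. The closest known reaction types are the generation of para-quinone methides from 4-hydroxybenzyl alcohols, ethers and 4-hydroxyphenyl epoxides, the acid-catalysed opening of 3-(2-hydroxyaryl)oxetanes by their own phenol to 3-(hydroxymethyl)-2,3-dihydrobenzofurans, and the quinone methide closure of an open beta-5 unit; opening an oxetane through a quinone methide is the unprecedented part, and release of roughly 25 kcal/mol of ring strain is its driving force. The dihydrofuran ring (O1, C2, C3, C3a, C7a) closes in the 5-exo-trig mode, an oxa-1,6-addition to the exocyclic methide double bond. The new stereocentre C2 is controlled by the existing C3 centre: the phenol should add to the methide face that places ring D trans to the hydroxymethyl group, and because the addition is reversible the thermodynamically preferred (2S,3R)-trans ring should result whatever the oxetane configuration, while C3 is untouched. The step must open only this unit and must break the benzylic, not the CH2–O, bond of the oxetane: the benzyl ether on ring A denies the other beta-5 unit a quinone methide and its benzylic oxygen sits in an unstrained silylene, and only the C2–O bond is conjugated with the ring-D phenoxide. The acetic acid buffer should keep the lactone and its alpha centre intact.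

Step 25
Reactants: 39 dihydrobenzofuran with silylene-protected open unit
Product: 40 mono-benzyl ether of the target (ring A 4-O-benzyl; all other hydroxyls free)
Conditions: HF·pyridine, pyridine, THF, 0 °C
Reagents that add atoms: none
Why: Fluoride cleavage of the silylene under buffered conditions while ring A is still O-benzylated, so that the freed (7S)-benzylic alcohol cannot ionise to a quinone methide and stays open.

Step 26
Reactants: 40 mono-benzyl ether
Product: 41 CNP0199264.2
Conditions: H2 (1 atm), Pd/C, EtOAc/MeOH, rt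
Reagents that add atoms: none
Why: Neutral hydrogenolysis of the single aryl benzyl ether; without acid the benzylic C–O bonds of the dihydrobenzofuran and of the secondary alcohol should survive.

**Compound list**

1 | methyl vanillate (methyl 4-hydroxy-3-methoxybenzoate) | COC(=O)c1ccc(O)c(OC)c1 | starting material
2 | allyl bromide | C=CCBr | starting material
3 | methyl 4-(allyloxy)-3-methoxybenzoate | COC(=O)c1ccc(OCC=C)c(OC)c1 | intermediate
4 | methyl 3-allyl-4-hydroxy-5-methoxybenzoate | COC(=O)c1cc(CC=C)c(O)c(OC)c1 | intermediate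
5 | methyl 3-allyl-5-methoxy-4-(triisopropylsilyloxy)benzoate | COC(=O)c1cc(CC=C)c(O[Si](C(C)C)(C(C)C)C(C)C)c(OC)c1 | intermediate
6 | methyl 3-methoxy-5-(2-oxoethyl)-4-(triisopropylsilyloxy)benzoate (not isolated) | COC(=O)c1cc(CC=O)c(O[Si](C(C)C)(C(C)C)C(C)C)c(OC)c1 | intermediate
7 | [3-methoxy-5-(methoxycarbonyl)-2-(triisopropylsilyloxy)phenyl]acetic acid | COC(=O)c1cc(CC(=O)O)c(O[Si](C(C)C)(C(C)C)C(C)C)c(OC)c1 | intermediate
8 | [3-methoxy-5-(methoxycarbonyl)-2-(triisopropylsilyloxy)phenyl]acetyl chloride | COC(=O)c1cc(CC(Cl)=O)c(O[Si](C(C)C)(C(C)C)C(C)C)c(OC)c1 | intermediate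
9 | (S)-4-benzyloxazolidin-2-one | O=C1N[C@@H](Cc2ccccc2)CO1 | starting material
10 | (S)-4-benzyl-3-{[3-methoxy-5-(methoxycarbonyl)-2-(triisopropylsilyloxy)phenyl]acetyl}oxazolidin-2-one | COC(=O)c1cc(OC)c(O[Si](C(C)C)(C(C)C)C(C)C)c(c1)CC(=O)N2[C@@H](Cc3ccccc3)COC2=O | intermediate
11 | 4-(benzyloxy)-3-methoxybenzaldehyde | COc1cc(C=O)ccc1OCc1ccccc1 | starting material
12 | O-trimethylsilyl ether of adduct 13 (not isolated) | COC(=O)c1cc(OC)c(O[Si](C(C)C)(C(C)C)C(C)C)c(c1)[C@@H](C(=O)N2[C@@H](Cc3ccccc3)COC2=O)[C@H](O[Si](C)(C)C)c4ccc(OCc5ccccc5)c(OC)c4 | intermediate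
13 | (S)-4-benzyl-3-{(2R,3S)-3-[4-(benzyloxy)-3-methoxyphenyl]-3-hydroxy-2-[3-methoxy-5-(methoxycarbonyl)-2-(triisopropylsilyloxy)phenyl]propanoyl}oxazolidin-2-one (anti) | COC(=O)c1cc(OC)c(O[Si](C(C)C)(C(C)C)C(C)C)c(c1)[C@@H](C(=O)N2[C@@H](Cc3ccccc3)COC2=O)[C@H](O)c4ccc(OCc5ccccc5)c(OC)c4 | intermediate
14 | methyl 3-{(1S,2S)-1-[4-(benzyloxy)-3-methoxyphenyl]-1,3-dihydroxypropan-2-yl}-5-methoxy-4-(triisopropylsilyloxy)benzoate | COC(=O)c1cc(OC)c(O[Si](C(C)C)(C(C)C)C(C)C)c(c1)[C@@H](CO)[C@H](O)c2ccc(OCc3ccccc3)c(OC)c2 | intermediate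
15 | methyl 3-{(4S,5S)-4-[4-(benzyloxy)-3-methoxyphenyl]-2,2-di-tert-butyl-1,3,2-dioxasilinan-5-yl}-5-methoxy-4-(triisopropylsilyloxy)benzoate | COC(=O)c1cc(OC)c(O[Si](C(C)C)(C(C)C)C(C)C)c(c1)[C@H]2CO[Si](C(C)(C)C)(C(C)(C)C)O[C@@H]2c3ccc(OCc4ccccc4)c(OC)c3 | intermediate
16 | {3-[(4S,5S)-4-(4-benzyloxy-3-methoxyphenyl)-2,2-di-tert-butyl-1,3,2-dioxasilinan-5-yl]-5-methoxy-4-(triisopropylsilyloxy)phenyl}methanol | OCc1cc(OC)c(O[Si](C(C)C)(C(C)C)C(C)C)c(c1)[C@H]2CO[Si](C(C)(C)C)(C(C)(C)C)O[C@@H]2c3ccc(OCc4ccccc4)c(OC)c3 | intermediate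
17 | ring-B bromide: the benzylic bromide corresponding to alcohol 16 | BrCc1cc(OC)c(O[Si](C(C)C)(C(C)C)C(C)C)c(c1)[C@H]2CO[Si](C(C)(C)C)(C(C)(C)C)O[C@@H]2c3ccc(OCc4ccccc4)c(OC)c3 | intermediate
18 | vanillin | COc1cc(C=O)ccc1O | starting material
19 | 3-methoxy-4-(triisopropylsilyloxy)benzaldehyde | COc1cc(C=O)ccc1O[Si](C(C)C)(C(C)C)C(C)C | intermediate
20 | (R)-4-benzyloxazolidin-2-one | O=C1N[C@H](Cc2ccccc2)CO1 | starting material
21 | (R)-4-benzyl-3-{[3-methoxy-5-(methoxycarbonyl)-2-(triisopropylsilyloxy)phenyl]acetyl}oxazolidin-2-one | COC(=O)c1cc(OC)c(O[Si](C(C)C)(C(C)C)C(C)C)c(c1)CC(=O)N2[C@H](Cc3ccccc3)COC2=O | intermediate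
22 | O-trimethylsilyl ether of adduct 23 (not isolated) | COC(=O)c1cc(OC)c(O[Si](C(C)C)(C(C)C)C(C)C)c(c1)[C@H](C(=O)N2[C@H](Cc3ccccc3)COC2=O)[C@@H](O[Si](C)(C)C)c4ccc(O[Si](C(C)C)(C(C)C)C(C)C)c(OC)c4 | intermediate
23 | (R)-4-benzyl-3-{(2S,3R)-3-hydroxy-3-[3-methoxy-4-(triisopropylsilyloxy)phenyl]-2-[3-methoxy-5-(methoxycarbonyl)-2-(triisopropylsilyloxy)phenyl]propanoyl}oxazolidin-2-one (anti) | COC(=O)c1cc(OC)c(O[Si](C(C)C)(C(C)C)C(C)C)c(c1)[C@H](C(=O)N2[C@H](Cc3ccccc3)COC2=O)[C@@H](O)c4ccc(O[Si](C(C)C)(C(C)C)C(C)C)c(OC)c4 | intermediate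
24 | methyl 3-{(1R,2R)-1,3-dihydroxy-1-[3-methoxy-4-(triisopropylsilyloxy)phenyl]propan-2-yl}-5-methoxy-4-(triisopropylsilyloxy)benzoate | COC(=O)c1cc(OC)c(O[Si](C(C)C)(C(C)C)C(C)C)c(c1)[C@H](CO)[C@@H](O)c2ccc(O[Si](C(C)C)(C(C)C)C(C)C)c(OC)c2 | intermediate
25 | primary tosylate of diol 24, (2R,3R) in the propyl chain | COC(=O)c1cc(OC)c(O[Si](C(C)C)(C(C)C)C(C)C)c(c1)[C@H](COS(=O)(=O)c2ccc(C)cc2)[C@@H](O)c3ccc(O[Si](C(C)C)(C(C)C)C(C)C)c(OC)c3 | intermediate
26 | methyl 3-methoxy-5-{(2R,3R)-2-[3-methoxy-4-(triisopropylsilyloxy)phenyl]oxetan-3-yl}-4-(triisopropylsilyloxy)benzoate (trans-oxetane) | COC(=O)c1cc(OC)c(O[Si](C(C)C)(C(C)C)C(C)C)c(c1)[C@@H]2CO[C@H]2c3ccc(O[Si](C(C)C)(C(C)C)C(C)C)c(OC)c3 | intermediate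
27 | (3-methoxy-5-{(2R,3R)-2-[3-methoxy-4-(triisopropylsilyloxy)phenyl]oxetan-3-yl}-4-(triisopropylsilyloxy)phenyl)methanol | OCc1cc(OC)c(O[Si](C(C)C)(C(C)C)C(C)C)c(c1)[C@@H]2CO[C@H]2c3ccc(O[Si](C(C)C)(C(C)C)C(C)C)c(OC)c3 | intermediate
28 | ring-C bromide: the benzylic bromide corresponding to alcohol 27 | BrCc1cc(OC)c(O[Si](C(C)C)(C(C)C)C(C)C)c(c1)[C@@H]2CO[C@H]2c3ccc(O[Si](C(C)C)(C(C)C)C(C)C)c(OC)c3 | intermediate
29 | methyl 4-chloro-4-oxobutanoate | COC(=O)CCC(Cl)=O | starting material
30 | (R)-4-benzyl-3-(4-methoxy-4-oxobutanoyl)oxazolidin-2-one | COC(=O)CCC(=O)N1[C@H](Cc2ccccc2)COC1=O | intermediate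
31 | sodium Z-enolate of imide 30 (not isolated) | [Na+].[O-]/C(=C\CC(=O)OC)N1[C@H](Cc2ccccc2)COC1=O | intermediate
32 | (R)-4-benzyl-3-[(2R)-2-(benzyl group B)-4-methoxy-4-oxobutanoyl]oxazolidin-2-one | COC(=O)C[C@@H](Cc1cc(OC)c(O[Si](C(C)C)(C(C)C)C(C)C)c(c1)[C@H]2CO[Si](C(C)(C)C)(C(C)(C)C)O[C@@H]2c3ccc(OCc4ccccc4)c(OC)c3)C(=O)N5[C@H](Cc6ccccc6)COC5=O | intermediate
33 | methyl (3R)-3-(benzyl group B)-4-hydroxybutanoate (not isolated) | COC(=O)C[C@@H](Cc1cc(OC)c(O[Si](C(C)C)(C(C)C)C(C)C)c(c1)[C@H]2CO[Si](C(C)(C)C)(C(C)(C)C)O[C@@H]2c3ccc(OCc4ccccc4)c(OC)c3)CO | intermediate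
34 | (4R)-4-(benzyl group B)dihydrofuran-2(3H)-one | O=C1C[C@@H](Cc2cc(OC)c(O[Si](C(C)C)(C(C)C)C(C)C)c(c2)[C@H]3CO[Si](C(C)(C)C)(C(C)(C)C)O[C@@H]3c4ccc(OCc5ccccc5)c(OC)c4)CO1 | intermediate
35 | lithium enolate of lactone 34 (not isolated) | [Li+].[O-]C1=C[C@@H](Cc2cc(OC)c(O[Si](C(C)C)(C(C)C)C(C)C)c(c2)[C@H]3CO[Si](C(C)(C)C)(C(C)(C)C)O[C@@H]3c4ccc(OCc5ccccc5)c(OC)c4)CO1 | intermediate
36 | (3R,4R)-3-(benzyl group C)-4-(benzyl group B)dihydrofuran-2(3H)-one | COc1cc([C@H]5O[Si](C(C)(C)C)(C(C)(C)C)OC[C@@H]5c2cc(C[C@H]3COC(=O)[C@@H]3Cc6cc(OC)c(O[Si](C(C)C)(C(C)C)C(C)C)c(c6)[C@@H]7CO[C@H]7c8ccc(O[Si](C(C)C)(C(C)C)C(C)C)c(OC)c8)cc(OC)c2O[Si](C(C)C)(C(C)C)C(C)C)ccc1OCc4ccccc4 | intermediate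
37 | tris-phenol of 36: the three triisopropylsilyl groups removed, oxetane and silylene intact (not isolated) | COc1cc([C@H]5O[Si](C(C)(C)C)(C(C)(C)C)OC[C@@H]5c2cc(C[C@H]3COC(=O)[C@@H]3Cc6cc(OC)c(O)c(c6)[C@@H]7CO[C@H]7c8ccc(O)c(OC)c8)cc(OC)c2O)ccc1OCc4ccccc4 | intermediate
38 | para-quinone methide from 37: oxetane opened, ring D as 2-methoxycyclohexa-2,5-dienone with exocyclic C7=C, C9–OH free, C8 (R); methide geometry not defined (not isolated) | COc1cc([C@H]5O[Si](C(C)(C)C)(C(C)(C)C)OC[C@@H]5c2cc(C[C@H]3COC(=O)[C@@H]3Cc6cc(OC)c(O)c(c6)[C@H](CO)C=C8C=CC(=O)C(OC)=C8)cc(OC)c2O)ccc1OCc4ccccc4 | intermediate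
39 | (3R,4R)-lactone with the (2S,3R)-dihydrobenzofuran closed, ring B and ring D phenols free, open unit as silylene, ring A O-benzyl | COc1cc([C@H]5O[Si](C(C)(C)C)(C(C)(C)C)OC[C@@H]5c2cc(C[C@H]3COC(=O)[C@@H]3Cc6cc(OC)c7c(c6)[C@H](CO)[C@@H](c8ccc(O)c(OC)c8)O7)cc(OC)c2O)ccc1OCc4ccccc4 | intermediate
40 | ring-A 4-O-benzyl ether of the target | COc1cc([C@@H](O)[C@H](CO)c2cc(C[C@H]3COC(=O)[C@@H]3Cc6cc(OC)c7c(c6)[C@H](CO)[C@@H](c8ccc(O)c(OC)c8)O7)cc(OC)c2O)ccc1OCc4ccccc4 | intermediate
41 | CNP0199264.2 | COc1cc([C@@H](O)[C@H](CO)c2cc(C[C@H]3COC(=O)[C@@H]3Cc3cc(OC)c4c(c3)[C@H](CO)[C@@H](c3ccc(O)c(OC)c3)O4)cc(OC)c2O)ccc1O | target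

**Step count and risks**

Total steps: 26. Longest linear sequence: 17 (steps 1–11, then 21–26).

Steps most likely to fail:

1. Step 24 (Proposed new method). The oxetane may stay closed under buffered fluoride once the phenols are free. Alternatively the quinone methide may be drained by tautomerisation to the styrene (loss of the hydrogen on C3) or by intermolecular capture before the ring-C phenol closes. The fallback uses known chemistry; it sets out from 36 and comes back at 39. Desilylation is run unbuffered (Bu4NF, THF, −20 °C) and the tris-phenol oxetane 37 is isolated. The ring is then closed by the known acid-catalysed opening of a 3-(2-hydroxyaryl)oxetane by its own phenol (catalytic diphenyl phosphate or LiN(SO2CF3)2, CH2Cl2, rt). Here the oxetane oxygen is activated electrophilically instead of relying on the phenoxide push. This fallback makes no compound outside the list (F0).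

2. Step 7 (step 14 is its mirror image and shares the risk). Anti/syn or facial selectivity may be insufficient, or the acidic arylacetyl aldolate may undergo retro-aldol cleavage or epimerise at C8. The fallback sets out from 21 and 11 and comes back at 14. A boron-mediated syn-aldol (Bu2BOTf, iPr2NEt, CH2Cl2, −78 to 0 °C) of the enantiomeric imide 21 with 11 should give the syn adduct F1, which already has the required C8 configuration. NaBH4 then gives the syn-diol F2. Selective acetylation of the primary hydroxyl (AcCl, 2,4,6-collidine, −78 °C) gives the mono-acetate F3. Mitsunobu inversion at C7 with 4-nitrobenzoic acid (PPh3, DIAD) gives the (7S)-diester F4. Methanolysis (K2CO3, MeOH, 0 °C) returns diol 14.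

3. Step 17. Grob fragmentation of the γ-tosyloxy alkoxide (to aldehyde 19 and a styrene) or elimination may outrun the 4-exo-tet closure. The fallback forgoes the oxetane; it sets out from 24 and comes back at 40. Diol 24 is locked as the silylene F5 (tBu2Si(OTf)2, 2,6-lutidine). Reduction with iBu2AlH gives the benzylic alcohol F6, and Appel bromination gives the bromide F7. Alkylation of lactone 34 through enolate 35 gives the bis-silylene lactone F8. Exhaustive desilylation (Bu4NF/AcOH, then HF·pyridine) gives the open form F9. The classical acid-catalysed quinone methide closure of an open beta-5 unit (catalytic diphenyl phosphate, CH2Cl2/THF) then closes only the unit whose 4-hydroxyphenyl group is free and should give 40.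

**Further compounds**

F0 | step 24 | none | none
F1 | step 7 | (R)-4-benzyl-3-{(2R,3R)-3-[4-(benzyloxy)-3-methoxyphenyl]-3-hydroxy-2-[3-methoxy-5-(methoxycarbonyl)-2-(triisopropylsilyloxy)phenyl]propanoyl}oxazolidin-2-one (syn adduct) | COC(=O)c1cc(OC)c(O[Si](C(C)C)(C(C)C)C(C)C)c(c1)[C@@H](C(=O)N2[C@H](Cc3ccccc3)COC2=O)[C@@H](O)c4ccc(OCc5ccccc5)c(OC)c4
F2 | step 7 | methyl 3-{(1R,2S)-1-[4-(benzyloxy)-3-methoxyphenyl]-1,3-dihydroxypropan-2-yl}-5-methoxy-4-(triisopropylsilyloxy)benzoate (syn-diol) | COC(=O)c1cc(OC)c(O[Si](C(C)C)(C(C)C)C(C)C)c(c1)[C@@H](CO)[C@@H](O)c2ccc(OCc3ccccc3)c(OC)c2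
F3 | step 7 | primary acetate of syn-diol F2 | COC(=O)c1cc(OC)c(O[Si](C(C)C)(C(C)C)C(C)C)c(c1)[C@@H](COC(C)=O)[C@@H](O)c2ccc(OCc3ccccc3)c(OC)c2
F4 | step 7 | (7S)-4-nitrobenzoate of F3 with C7 inverted, (7S,8S) | COC(=O)c1cc(OC)c(O[Si](C(C)C)(C(C)C)C(C)C)c(c1)[C@@H](COC(C)=O)[C@H](OC(=O)c2ccc(cc2)[N+]([O-])=O)c3ccc(OCc4ccccc4)c(OC)c3
F5 | step 17 | methyl 3-{(4R,5R)-2,2-di-tert-butyl-4-[3-methoxy-4-(triisopropylsilyloxy)phenyl]-1,3,2-dioxasilinan-5-yl}-5-methoxy-4-(triisopropylsilyloxy)benzoate | COC(=O)c1cc(OC)c(O[Si](C(C)C)(C(C)C)C(C)C)c(c1)[C@@H]2CO[Si](C(C)(C)C)(C(C)(C)C)O[C@H]2c3ccc(O[Si](C(C)C)(C(C)C)C(C)C)c(OC)c3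
F6 | step 17 | benzylic alcohol from F5 | OCc1cc(OC)c(O[Si](C(C)C)(C(C)C)C(C)C)c(c1)[C@@H]2CO[Si](C(C)(C)C)(C(C)(C)C)O[C@H]2c3ccc(O[Si](C(C)C)(C(C)C)C(C)C)c(OC)c3
F7 | step 17 | benzylic bromide from F6 | BrCc1cc(OC)c(O[Si](C(C)C)(C(C)C)C(C)C)c(c1)[C@@H]2CO[Si](C(C)(C)C)(C(C)(C)C)O[C@H]2c3ccc(O[Si](C(C)C)(C(C)C)C(C)C)c(OC)c3
F8 | step 17 | (3R,4R)-lactone carrying both units as silylenes | COc1cc([C@H]5O[Si](C(C)(C)C)(C(C)(C)C)OC[C@@H]5c2cc(C[C@H]3COC(=O)[C@@H]3Cc6cc(OC)c(O[Si](C(C)C)(C(C)C)C(C)C)c(c6)[C@@H]7CO[Si](C(C)(C)C)(C(C)(C)C)O[C@H]7c8ccc(O[Si](C(C)C)(C(C)C)C(C)C)c(OC)c8)cc(OC)c2O[Si](C(C)C)(C(C)C)C(C)C)ccc1OCc4ccccc4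
F9 | step 17 | fully desilylated open form: both units as free 1,3-diols, ring A O-benzyl | COc1cc([C@@H](O)[C@H](CO)c2cc(C[C@H]3COC(=O)[C@@H]3Cc6cc(OC)c(O)c(c6)[C@H](CO)[C@@H](O)c8ccc(O)c(OC)c8)cc(OC)c2O)ccc1OCc4ccccc4
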